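**Plan**
- Ring A carbons are C1'–C6' (C1' bears the carbonyl group) and chain carbons are C1''–C8''. Ring A is a 2-alkylresorcinol: the chain sits on C3' between the oxygen-bearing C2' and C4', and C5'/C6' are unsubstituted. A vinylketene–siloxyalkyne benzannulation writes exactly this pattern, with O2' free and O4' silylated.
- Retrosynthesis: cut the aryl–carbonyl bond C1'–C(=O) first (aryllithium plus cinnamoyl Weinreb amide). Then open ring A at C1'–C2', C2'–C3' and C4'–C5' (cyclobutenone plus chain-bearing ynol ether). Then cut C3'–C1'' (ethynyl plus allylic bromide).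
- Forward: geranyl acetate is oxidised at its terminus and extended to a terminal alkyne, then to the triisopropylsilyl ynol ether. Ring A is grown around the alkyne carbons. Ring B with the enone carbons is joined in one operation, and two deprotections finish.
- Stereochemistry: C6'' (R) comes from a Shi epoxidation and is carried unchanged through the epoxide-to-allylic-alcohol isomerisation. The 2''E alkene comes from geranyl acetate, and the enone E alkene from a Horner–Wadsworth–Emmons reaction.

Key step: step 10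

Remark: the D-fructose-derived Shi ketone is taken to give the (R)-epoxide at C6'' by the spiro transition-state model; should the sense prove opposite, the enantiomeric ketone would be used.

Step 1
Reactants: 1 geranyl acetate
Product: 2 (2E)-5-[(2R)-3,3-dimethyloxiran-2-yl]-3-methylpent-2-en-1-yl acetate
Conditions: D-fructose-derived Shi ketone (30 mol %), Oxone (2KHSO5·KHSO4·K2SO4), K2CO3, Bu4NHSO4 (cat.), MeCN/CH2(OMe)2/aq Na2B4O7 buffer, 0 °C
Reagents that add atoms: potassium peroxymonosulfate (active part of Oxone), [K+].[O-]S(=O)(=O)OO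
Why: Shi asymmetric epoxidation, in which the chiral dioxirane attacks the electron-richer 6,7-alkene (the 2,3-alkene is deactivated by the allylic acetate) through a spiro transition state that should place oxygen on the face giving the R configuration at the epoxide CH.

Step 2
Reactants: 2 (2E)-5-[(2R)-3,3-dimethyloxiran-2-yl]-3-methylpent-2-en-1-yl acetate
Product: 3 (2E,6R)-6-hydroxy-3,7-dimethylocta-2,7-dien-1-yl acetate
Conditions: Et2AlCl, lithium 2,2,6,6-tetramethylpiperidide (4 equiv each), toluene, 0 °C; aq potassium sodium tartrate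
Reagents that add atoms: none
Why: Aluminium-amide-promoted epoxide-to-allylic-alcohol isomerisation, in which aluminium binds the epoxide oxygen and the hindered amide removes a proton from a C7 methyl group in a cyclic syn-elimination, so the isopropenyl carbinol forms with the C6–O bond and its R configuration untouched, the amide being too bulky to attack the acetate.

Step 3
Reactants: 3 (2E,6R)-6-hydroxy-3,7-dimethylocta-2,7-dien-1-yl acetate
Product: 4 (2E,6R)-6-(tert-butyldimethylsilyloxy)-3,7-dimethylocta-2,7-dien-1-yl acetate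
Conditions: TBSCl, imidazole, DMF, rt
Reagents that add atoms: tert-butyldimethylsilyl chloride, CC(C)(C)[Si](C)(C)Cl
Why: Standard silylation of a secondary alcohol with a silyl chloride and imidazole, which leaves the acetate, both alkenes and the stereocentre unaffected.

Step 4
Reactants: 4 (2E,6R)-6-(tert-butyldimethylsilyloxy)-3,7-dimethylocta-2,7-dien-1-yl acetate
Product: 5 (2E,6R)-6-(tert-butyldimethylsilyloxy)-3,7-dimethylocta-2,7-dien-1-ol
Conditions: K2CO3 (cat.), MeOH, 0 °C to rt
Reagents that add atoms: none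
Why: Base-catalysed transesterification (methanolysis) removes the acetate while the secondary silyl ether is stable to K2CO3 in MeOH.

Step 5
Reactants: 5 (2E,6R)-6-(tert-butyldimethylsilyloxy)-3,7-dimethylocta-2,7-dien-1-ol
Product: 6 (2E,6R)-1-bromo-6-(tert-butyldimethylsilyloxy)-3,7-dimethylocta-2,7-diene
Conditions: CBr4, PPh3, CH2Cl2, 0 °C; used without storage
Reagents that add atoms: carbon tetrabromide, BrC(Br)(Br)Br
Why: Appel reaction, in which bromide displaces the alkoxyphosphonium ion of the primary allylic alcohol under near-neutral conditions that spare the silyl ether and the E alkene.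

Step 6
Reactants: 6 (2E,6R)-1-bromo-6-(tert-butyldimethylsilyloxy)-3,7-dimethylocta-2,7-diene
Product: 7 (4E,8R)-8-(tert-butyldimethylsilyloxy)-5,9-dimethyldeca-4,9-dien-1-yne
Conditions: HC≡CMgBr, CuCl (10 mol %), THF, 0 °C to rt
Reagents that add atoms: ethynylmagnesium bromide, C#C[Mg]Br
Why: Copper-catalysed SN2 coupling of an allylic bromide with an alkynyl Grignard reagent, which for geranyl-type halides should give the linear skipped enyne with the E geometry retained.

Step 7
Reactants: 7 (4E,8R)-8-(tert-butyldimethylsilyloxy)-5,9-dimethyldeca-4,9-dien-1-yne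
Product: 10 (4E,8R)-8-(tert-butyldimethylsilyloxy)-5,9-dimethyl-1-(triisopropylsilyloxy)deca-4,9-dien-1-yne, via lithium acetylide 8 (not isolated), via lithium ynolate 9 (not isolated)
Conditions: LiN(SiMe3)2, THF, −78 °C; LiOO-t-Bu (from t-BuOOH and LiN(SiMe3)2), −78 to 0 °C; i-Pr3SiOTf, −78 to 0 °C
Reagents that add atoms: tert-butyl hydroperoxide, CC(C)(C)OO; triisopropylsilyl trifluoromethanesulfonate, CC(C)[Si](OS(=O)(=O)C(F)(F)F)(C(C)C)C(C)C
Why: Oxidation of a lithium acetylide by lithium tert-butyl peroxide to the lithium ynolate followed by O-silylation, where the amide base at −78 °C removes only the acetylenic proton and the bulky silyl triflate reacts at oxygen to give an isolable triisopropylsilyl ynol ether.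

Step 8
Reactants: 11 3-oxocyclobutanecarboxylic acid
Product: 12 3-bromocyclobutanone
Conditions: HgO, Br2, MgSO4, CH2Cl2, reflux
Reagents that add atoms: bromine, BrBr
Why: Hunsdiecker-type bromodecarboxylation (HgO/Br2 variant), in which the acyl hypobromite fragments with loss of CO2 to a cyclobutyl radical that is brominated.

Step 9
Reactants: 12 3-bromocyclobutanone
Product: 13 cyclobut-2-en-1-one
Conditions: Bu3N, neat, rt, vacuum transfer into a −78 °C trap; kept as a cold toluene solution
Reagents that add atoms: none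
Why: E1cB dehydrobromination of a β-bromo ketone by a tertiary amine, with the volatile enone removed from the base as it forms to limit oligomerisation.

Step 10
Reactants: 10 (4E,8R)-8-(tert-butyldimethylsilyloxy)-5,9-dimethyl-1-(triisopropylsilyloxy)deca-4,9-dien-1-yne; 13 cyclobut-2-en-1-one
Product: 18 2-[(2E,6R)-6-(tert-butyldimethylsilyloxy)-3,7-dimethylocta-2,7-dien-1-yl]-3-(triisopropylsilyloxy)phenol, via vinylketene 14 (not isolated), via 4-vinylcyclobutenone 15 (not isolated), via dienylketene 16 (not isolated), via cyclohexa-2,4-dienone 17 (not isolated)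
Conditions: 13 (2 equiv, slow addition in toluene) to 10, toluene, 80 °C; then 110 °C
Reagents that add atoms: none
Why: Heating opens cyclobutenone 13 by four-electron electrocyclic ring opening to vinylketene 14, which undergoes a [2+2] cycloaddition with ynol ether 10, the nucleophilic chain-bearing alkyne carbon bonding to the ketene carbonyl carbon (C2'–C3') and the oxygen-bearing alkyne carbon to the ketene α-carbon (C4'–C5') to give 4-vinylcyclobutenone 15. A second four-electron opening of 15 gives dienylketene 16, and ring A closes by a thermal six-electron disrotatory electrocyclisation that joins the ketene carbon to the vinyl terminus (C1'–C2'), the cyclohexa-2,4-dienone 17 then tautomerising to phenol 18. The closest known reaction type is the Danheiser benzannulation of cyclobutenones with trialkylsiloxyalkynes, which gives resorcinol monosilyl ethers. No stereocentre is created, because the sp3 carbon of 15 becomes planar again, and the C6'' silyl ether and the 2''E alkene are spectators. The step needs regioselectivity, secured by the polarisation of the siloxyalkyne, and chemoselectivity for the alkyne over the three chain alkenes, secured because isolated alkenes are far poorer ketenophiles than an electron-rich ynol ether. The bulky triisopropylsilyl group should stay on O4', so the two ring A oxygens emerge differentiated.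

Step 11
Reactants: 18 2-[(2E,6R)-6-(tert-butyldimethylsilyloxy)-3,7-dimethylocta-2,7-dien-1-yl]-3-(triisopropylsilyloxy)phenol
Product: 19 1-(methoxymethoxy)-2-[(2E,6R)-6-(tert-butyldimethylsilyloxy)-3,7-dimethylocta-2,7-dien-1-yl]-3-(triisopropylsilyloxy)benzene
Conditions: MOMCl, i-Pr2NEt, CH2Cl2, 0 °C to rt
Reagents that add atoms: chloromethyl methyl ether, COCCl
Why: O-alkylation of the free phenol with chloromethyl methyl ether and a hindered amine base, which leaves both silyl ethers intact and installs the group that later directs metalation.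

Step 12
Reactants: 20 3,4-dihydroxybenzaldehyde
Product: 21 3,4-bis(tert-butyldimethylsilyloxy)benzaldehyde
Conditions: TBSCl, imidazole, DMF, rt
Reagents that add atoms: tert-butyldimethylsilyl chloride, CC(C)(C)[Si](C)(C)Cl
Why: Standard bis-silylation of a catechol with a silyl chloride and imidazole.

Step 13
Reactants: 21 3,4-bis(tert-butyldimethylsilyloxy)benzaldehyde
Product: 22 (2E)-3-[3,4-bis(tert-butyldimethylsilyloxy)phenyl]-N-methoxy-N-methylprop-2-enamide
Conditions: (EtO)2P(O)CH2C(O)N(OMe)Me, NaH, THF, 0 °C to rt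
Reagents that add atoms: diethyl [2-(methoxy(methyl)amino)-2-oxoethyl]phosphonate, CCOP(=O)(CC(=O)N(C)OC)OCC
Why: Horner–Wadsworth–Emmons olefination with a stabilised phosphonate carbanion, which should give the E enamide and spares the aryl silyl ethers because no hydroxide is present.

Step 14
Reactants: 19 1-(methoxymethoxy)-2-[(2E,6R)-6-(tert-butyldimethylsilyloxy)-3,7-dimethylocta-2,7-dien-1-yl]-3-(triisopropylsilyloxy)benzene; 22 (2E)-3-[3,4-bis(tert-butyldimethylsilyloxy)phenyl]-N-methoxy-N-methylprop-2-enamide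
Product: 25 (2E)-3-[3,4-bis(tert-butyldimethylsilyloxy)phenyl]-1-{2-(methoxymethoxy)-3-[(2E,6R)-6-(tert-butyldimethylsilyloxy)-3,7-dimethylocta-2,7-dien-1-yl]-4-(triisopropylsilyloxy)phenyl}prop-2-en-1-one, via aryllithium 23 (not isolated), via tetrahedral lithium alkoxide 24 (not isolated)
Conditions: n-BuLi, TMEDA, Et2O, 0 °C; then 22, THF, −78 to 0 °C; then H2O
Reagents that add atoms: none
Why: Directed ortho-metalation followed by Weinreb ketone synthesis, in which the MOM oxygens direct n-BuLi to C1' (C3' is blocked and the bulky silyloxy group does not direct) and the aryllithium adds 1,2 to the amide carbonyl to give a chelated tetrahedral adduct that releases the E enone only on work-up.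

Step 15
Reactants: 25 (2E)-3-[3,4-bis(tert-butyldimethylsilyloxy)phenyl]-1-{2-(methoxymethoxy)-3-[(2E,6R)-6-(tert-butyldimethylsilyloxy)-3,7-dimethylocta-2,7-dien-1-yl]-4-(triisopropylsilyloxy)phenyl}prop-2-en-1-one
Product: 26 (2E)-3-(3,4-dihydroxyphenyl)-1-{4-hydroxy-3-[(2E,6R)-6-hydroxy-3,7-dimethylocta-2,7-dien-1-yl]-2-(methoxymethoxy)phenyl}prop-2-en-1-one
Conditions: Bu4NF, AcOH, THF (degassed), 0 °C to rt
Reagents that add atoms: none
Why: Fluoride-mediated cleavage of all four silyl ethers, driven by Si–F bond formation, with AcOH buffering and the still-protected O2' keeping the chalcone from closing to a flavanone.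

Step 16
Reactants: 26 (2E)-3-(3,4-dihydroxyphenyl)-1-{4-hydroxy-3-[(2E,6R)-6-hydroxy-3,7-dimethylocta-2,7-dien-1-yl]-2-(methoxymethoxy)phenyl}prop-2-en-1-one
Product: 27 (2E)-1-{2,4-dihydroxy-3-[(2E,6R)-6-hydroxy-3,7-dimethylocta-2,7-dien-1-yl]phenyl}-3-(3,4-dihydroxyphenyl)prop-2-en-1-one
Conditions: dilute HCl, MeOH, rt
Reagents that add atoms: none
Why: Acid-catalysed acetal methanolysis of the MOM ether, which is especially labile next to the chelating carbonyl group, under conditions mild enough to spare the allylic alcohol, the trisubstituted alkene ortho to the phenols and the enone.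

**Compound list**
1 | geranyl acetate | CC(C)=CCC/C(C)=C/COC(C)=O | starting material
2 | (2E)-5-[(2R)-3,3-dimethyloxiran-2-yl]-3-methylpent-2-en-1-yl acetate | CC1(C)O[C@@H]1CC/C(C)=C/COC(C)=O | intermediate
3 | (2E,6R)-6-hydroxy-3,7-dimethylocta-2,7-dien-1-yl acetate | C=C(C)[C@H](O)CC/C(C)=C/COC(C)=O | intermediate
4 | (2E,6R)-6-(tert-butyldimethylsilyloxy)-3,7-dimethylocta-2,7-dien-1-yl acetate | C=C(C)[C@H](O[Si](C)(C)C(C)(C)C)CC/C(C)=C/COC(C)=O | intermediate
5 | (2E,6R)-6-(tert-butyldimethylsilyloxy)-3,7-dimethylocta-2,7-dien-1-ol | C=C(C)[C@H](O[Si](C)(C)C(C)(C)C)CC/C(C)=C/CO | intermediate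
6 | (2E,6R)-1-bromo-6-(tert-butyldimethylsilyloxy)-3,7-dimethylocta-2,7-diene | C=C(C)[C@H](O[Si](C)(C)C(C)(C)C)CC/C(C)=C/CBr | intermediate
7 | (4E,8R)-8-(tert-butyldimethylsilyloxy)-5,9-dimethyldeca-4,9-dien-1-yne | C=C(C)[C@H](O[Si](C)(C)C(C)(C)C)CC/C(C)=C/CC#C | intermediate
8 | lithium acetylide of 7 (formed in the flask) | C=C(C)[C@H](O[Si](C)(C)C(C)(C)C)CC/C(C)=C/CC#C[Li] | intermediate
9 | lithium ynolate, lithium (4E,8R)-8-(tert-butyldimethylsilyloxy)-5,9-dimethyldeca-4,9-dien-1-yn-1-olate (formed in the flask) | C=C(C)[C@H](O[Si](C)(C)C(C)(C)C)CC/C(C)=C/CC#CO[Li] | intermediate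
10 | (4E,8R)-8-(tert-butyldimethylsilyloxy)-5,9-dimethyl-1-(triisopropylsilyloxy)deca-4,9-dien-1-yne | C=C(C)[C@H](O[Si](C)(C)C(C)(C)C)CC/C(C)=C/CC#CO[Si](C(C)C)(C(C)C)C(C)C | intermediate
11 | 3-oxocyclobutanecarboxylic acid | O=C1CC(C(=O)O)C1 | starting material
12 | 3-bromocyclobutanone | O=C1CC(Br)C1 | intermediate
13 | cyclobut-2-en-1-one | O=C1C=CC1 | intermediate
14 | vinylketene, buta-1,3-dien-1-one (formed in the flask) | C=CC=C=O | intermediate
15 | 2-[(2E,6R)-6-(tert-butyldimethylsilyloxy)-3,7-dimethylocta-2,7-dien-1-yl]-3-(triisopropylsilyloxy)-4-vinylcyclobut-2-en-1-one, both configurations at C4 (formed in the flask) | C=C(C)[C@H](O[Si](C)(C)C(C)(C)C)CC/C(C)=C/CC1=C(O[Si](C(C)C)(C(C)C)C(C)C)C(C=C)C1=O | intermediate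
16 | dienylketene, 2-alkyl-3-(triisopropylsilyloxy)hexa-1,3,5-trien-1-one with the vinyl group cis to the ketene carbon (formed in the flask) | C=C(C)[C@H](O[Si](C)(C)C(C)(C)C)CC/C(C)=C/CC(=C=O)/C(O[Si](C(C)C)(C(C)C)C(C)C)=C\C=C | intermediate
17 | 2-[(2E,6R)-6-(tert-butyldimethylsilyloxy)-3,7-dimethylocta-2,7-dien-1-yl]-3-(triisopropylsilyloxy)cyclohexa-2,4-dien-1-one (formed in the flask) | C=C(C)[C@H](O[Si](C)(C)C(C)(C)C)CC/C(C)=C/CC1=C(O[Si](C(C)C)(C(C)C)C(C)C)C=CCC1=O | intermediate
18 | 2-[(2E,6R)-6-(tert-butyldimethylsilyloxy)-3,7-dimethylocta-2,7-dien-1-yl]-3-(triisopropylsilyloxy)phenol | C=C(C)[C@H](O[Si](C)(C)C(C)(C)C)CC/C(C)=C/Cc1c(O)cccc1O[Si](C(C)C)(C(C)C)C(C)C | intermediate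
19 | 1-(methoxymethoxy)-2-[(2E,6R)-6-(tert-butyldimethylsilyloxy)-3,7-dimethylocta-2,7-dien-1-yl]-3-(triisopropylsilyloxy)benzene | C=C(C)[C@H](O[Si](C)(C)C(C)(C)C)CC/C(C)=C/Cc1c(OCOC)cccc1O[Si](C(C)C)(C(C)C)C(C)C | intermediate
20 | 3,4-dihydroxybenzaldehyde | O=Cc1ccc(O)c(O)c1 | starting material
21 | 3,4-bis(tert-butyldimethylsilyloxy)benzaldehyde | O=Cc1ccc(O[Si](C)(C)C(C)(C)C)c(O[Si](C)(C)C(C)(C)C)c1 | intermediate
22 | (2E)-3-[3,4-bis(tert-butyldimethylsilyloxy)phenyl]-N-methoxy-N-methylprop-2-enamide | CON(C)C(=O)/C=C/c1ccc(O[Si](C)(C)C(C)(C)C)c(O[Si](C)(C)C(C)(C)C)c1 | intermediate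
23 | aryllithium, 19 lithiated at C1' ortho to the MOM ether (formed in the flask) | C=C(C)[C@H](O[Si](C)(C)C(C)(C)C)CC/C(C)=C/Cc1c(OCOC)c([Li])ccc1O[Si](C(C)C)(C(C)C)C(C)C | intermediate
24 | tetrahedral lithium alkoxide from addition of 23 to 22, both configurations at the new carbon (formed in the flask) | C=C(C)[C@H](O[Si](C)(C)C(C)(C)C)CC/C(C)=C/Cc1c(OCOC)c(C(O[Li])(N(C)OC)/C=C/c2ccc(O[Si](C)(C)C(C)(C)C)c(O[Si](C)(C)C(C)(C)C)c2)ccc1O[Si](C(C)C)(C(C)C)C(C)C | intermediate
25 | (2E)-3-[3,4-bis(tert-butyldimethylsilyloxy)phenyl]-1-{2-(methoxymethoxy)-3-[(2E,6R)-6-(tert-butyldimethylsilyloxy)-3,7-dimethylocta-2,7-dien-1-yl]-4-(triisopropylsilyloxy)phenyl}prop-2-en-1-one | C=C(C)[C@H](O[Si](C)(C)C(C)(C)C)CC/C(C)=C/Cc1c(OCOC)c(C(=O)/C=C/c2ccc(O[Si](C)(C)C(C)(C)C)c(O[Si](C)(C)C(C)(C)C)c2)ccc1O[Si](C(C)C)(C(C)C)C(C)C | intermediate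
26 | (2E)-3-(3,4-dihydroxyphenyl)-1-{4-hydroxy-3-[(2E,6R)-6-hydroxy-3,7-dimethylocta-2,7-dien-1-yl]-2-(methoxymethoxy)phenyl}prop-2-en-1-one | C=C(C)[C@H](O)CC/C(C)=C/Cc1c(OCOC)c(C(=O)/C=C/c2ccc(O)c(O)c2)ccc1O | intermediate
27 | (2E)-1-{2,4-dihydroxy-3-[(2E,6R)-6-hydroxy-3,7-dimethylocta-2,7-dien-1-yl]phenyl}-3-(3,4-dihydroxyphenyl)prop-2-en-1-one | C=C(C)[C@H](O)CC/C(C)=C/Cc1c(O)ccc(C(=O)/C=C/c2ccc(O)c(O)c2)c1O | target

**Step count**
Total: 16 steps. Longest linear sequence: 12 steps (steps 1–7, 10, 11, 14, 15, 16 from geranyl acetate).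

**Steps most likely to fail**

1. Step 10. Unsubstituted cyclobutenone may oligomerise, or the vinylketene may dimerise or be captured by the product phenol, before it meets the ynol ether, so that little ring A forms. Fallback, from 10 back to 18: the same vinylketene is generated without heating by a photochemical Wolff rearrangement. The kinetic lithium enolate of methyl vinyl ketone (LiN(SiMe3)2, THF, −78 °C) would be acylated with CF3CO2CH2CF3 to 1,1,1-trifluorohex-5-ene-2,4-dione F1. Detrifluoroacetylative diazo transfer (MsN3, Et3N, H2O, MeCN) would then give 1-diazobut-3-en-2-one F2. Irradiation of F2 with 10 (300 nm, ClCH2CH2Cl, rt), then brief warming to 80 °C to complete the electrocyclic steps, should deliver 18.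

2. Step 14. n-BuLi may remove a proton from the doubly activated benzylic–allylic C1'' methylene instead of the ring proton at C1', or the organolithium may add in conjugate fashion to the enamide. Fallback, from 18 back to 25, uses the free phenol to direct the new carbon:
   - Magnesium-mediated ortho-formylation (MgCl2, Et3N, paraformaldehyde, MeCN, reflux) would give 2-hydroxy-3-[(2E,6R)-6-(tert-butyldimethylsilyloxy)-3,7-dimethylocta-2,7-dien-1-yl]-4-(triisopropylsilyloxy)benzaldehyde F3.
   - MOMCl/i-Pr2NEt would give its MOM ether F4.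
   - MeMgBr (THF, −78 °C) would give the 1-arylethanol F5 as an epimer mixture.
   - Dess–Martin periodinane would give the 1-arylethanone F6.
   - The lithium enolate of F6 (LiN(SiMe3)2, THF, −78 °C) and aldehyde 21 would give the β-hydroxy ketone F7.
   - MsCl/Et3N would give the β-mesyloxy ketone F8, and DBU would eliminate it to the E enone 25.

3. Step 2. The aluminium amide may be consumed by enolisation or cleavage of the acetate, or may abstract a C5 proton, giving a mixture instead of the isopropenyl carbinol. Fallback, from 2 back to 3: silyl-triflate-induced epoxide opening and elimination (Me3SiOTf, 2,6-lutidine, toluene, −78 °C; then DBU) would give (2E,6R)-3,7-dimethyl-6-(trimethylsilyloxy)octa-2,7-dien-1-yl acetate F9. Its trimethylsilyl ether would be removed with citric acid in MeOH, which leaves the acetate in place, to give 3.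

**Further compounds**
F1 | step 10 | 1,1,1-trifluorohex-5-ene-2,4-dione | C=CC(=O)CC(=O)C(F)(F)F
F2 | step 10 | 1-diazobut-3-en-2-one | C=CC(=O)C=[N+]=[N-]
F3 | step 14 | 2-hydroxy-3-[(2E,6R)-6-(tert-butyldimethylsilyloxy)-3,7-dimethylocta-2,7-dien-1-yl]-4-(triisopropylsilyloxy)benzaldehyde | C=C(C)[C@H](O[Si](C)(C)C(C)(C)C)CC/C(C)=C/Cc1c(O)c(C=O)ccc1O[Si](C(C)C)(C(C)C)C(C)C
F4 | step 14 | 2-(methoxymethoxy)-3-[(2E,6R)-6-(tert-butyldimethylsilyloxy)-3,7-dimethylocta-2,7-dien-1-yl]-4-(triisopropylsilyloxy)benzaldehyde | C=C(C)[C@H](O[Si](C)(C)C(C)(C)C)CC/C(C)=C/Cc1c(OCOC)c(C=O)ccc1O[Si](C(C)C)(C(C)C)C(C)C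
F5 | step 14 | 1-{2-(methoxymethoxy)-3-[(2E,6R)-6-(tert-butyldimethylsilyloxy)-3,7-dimethylocta-2,7-dien-1-yl]-4-(triisopropylsilyloxy)phenyl}ethanol, epimer mixture at the carbinol | C=C(C)[C@H](O[Si](C)(C)C(C)(C)C)CC/C(C)=C/Cc1c(OCOC)c(C(C)O)ccc1O[Si](C(C)C)(C(C)C)C(C)C
F6 | step 14 | 1-{2-(methoxymethoxy)-3-[(2E,6R)-6-(tert-butyldimethylsilyloxy)-3,7-dimethylocta-2,7-dien-1-yl]-4-(triisopropylsilyloxy)phenyl}ethanone | C=C(C)[C@H](O[Si](C)(C)C(C)(C)C)CC/C(C)=C/Cc1c(OCOC)c(C(C)=O)ccc1O[Si](C(C)C)(C(C)C)C(C)C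
F7 | step 14 | 3-[3,4-bis(tert-butyldimethylsilyloxy)phenyl]-3-hydroxy-1-{2-(methoxymethoxy)-3-[(2E,6R)-6-(tert-butyldimethylsilyloxy)-3,7-dimethylocta-2,7-dien-1-yl]-4-(triisopropylsilyloxy)phenyl}propan-1-one, epimer mixture at the carbinol | C=C(C)[C@H](O[Si](C)(C)C(C)(C)C)CC/C(C)=C/Cc1c(OCOC)c(C(=O)CC(O)c2ccc(O[Si](C)(C)C(C)(C)C)c(O[Si](C)(C)C(C)(C)C)c2)ccc1O[Si](C(C)C)(C(C)C)C(C)C
F8 | step 14 | methanesulfonate of F7 at the benzylic carbinol, epimer mixture | C=C(C)[C@H](O[Si](C)(C)C(C)(C)C)CC/C(C)=C/Cc1c(OCOC)c(C(=O)CC(OS(C)(=O)=O)c2ccc(O[Si](C)(C)C(C)(C)C)c(O[Si](C)(C)C(C)(C)C)c2)ccc1O[Si](C(C)C)(C(C)C)C(C)C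
F9 | step 2 | (2E,6R)-3,7-dimethyl-6-(trimethylsilyloxy)octa-2,7-dien-1-yl acetate | C=C(C)[C@H](O[Si](C)(C)C)CC/C(C)=C/COC(C)=O
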